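**Strategy.** Ring B is disconnected at C7–C8 as the aldol condensation that ends a Robinson-type annulation. The precursor is a monocyclic ring-A enone (C5=C10, acetyl at C5) whose C18 oxygen carries an acetoacetate. Base makes this tether add C9 to C10 from the face of C18, setting the quaternary C10 relative to C4 through a temporary seven-membered lactone, and the C7 enolate then closes ring B onto C8 and dehydrates. The step exploits the 3-methylcyclohex-2-enone hidden in ring B (C6, C7, C8, C17) and the cis relation of C18 and C9 across ring A. Lactone opening, epoxidation and dissolving-metal reduction install the 6,8-diol; radical allylation adds the diene.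

Key step: step 9

Remark: labdane numbering is used from compound 11 on (C11 on C9, C17 on C8, C18/C19 on C4, C20 on C10; "pentanor" = C12–C16 absent). β means the decalin face that carries C20, α the opposite face; the SMILES strings fix the absolute configuration.

Step 1
Reactants: 1 ethyl 2-oxocyclohexane-1-carboxylate
Product: 2 ethyl (1R,2R)-2-hydroxycyclohexane-1-carboxylate
Conditions: H2 (100 atm), RuBr2[(R)-BINAP] (cat.), CH2Cl2, 50 °C
Reagents that add atoms: none
Why: Noyori asymmetric hydrogenation under dynamic kinetic resolution: the β-keto ester racemizes through its enol faster than it is reduced, and the (R)-BINAP ruthenium catalyst should deliver hydrogen to one carbonyl face to set the 2R carbinol, the centre that steers step 2.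

Step 2
Reactants: 2 ethyl (1R,2R)-2-hydroxycyclohexane-1-carboxylate
Product: 3 ethyl (1S,2R)-2-hydroxy-1-methylcyclohexane-1-carboxylate
Conditions: LiN(i-Pr)2 (2.2 equiv), THF, −50 to −20 °C; MeI, DMPU, −78 to 0 °C; aq NH4Cl
Reagents that add atoms: iodomethane CI
Why: Fráter–Seebach alkylation: the chelated lithium alkoxide–enolate is attacked by MeI anti to the C2–O bond, so the new methyl is trans to the hydroxyl and the quaternary carbon (later C4) forms as 1S.

Step 3
Reactants: 3 ethyl (1S,2R)-2-hydroxy-1-methylcyclohexane-1-carboxylate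
Product: 4 ethyl (1S)-1-methyl-2-oxocyclohexane-1-carboxylate
Conditions: Dess–Martin periodinane, CH2Cl2, rt
Reagents that add atoms: none
Why: Dess–Martin oxidation of the secondary alcohol; the quaternary stereocentre has no α-hydrogen and cannot epimerize.

Step 4
Reactants: 4 ethyl (1S)-1-methyl-2-oxocyclohexane-1-carboxylate
Product: 5 ethyl (1S)-1,3-dimethyl-2-oxocyclohexane-1-carboxylate (both C3 epimers)
Conditions: LiN(i-Pr)2, THF, −78 °C; MeI, −78 to 0 °C
Reagents that add atoms: iodomethane CI
Why: Kinetic enolate alkylation at the only enolizable position (C3, later C10); the new centre forms as a mixture, which does not matter because it becomes sp2 in step 5.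

Step 5
Reactants: 5 ethyl (1S)-1,3-dimethyl-2-oxocyclohexane-1-carboxylate
Product: 6 ethyl (1S)-1,3-dimethyl-2-[(trifluoromethanesulfonyl)oxy]cyclohex-2-ene-1-carboxylate
Conditions: KN(SiMe3)2, THF, −78 °C; PhNTf2, −78 °C to rt; aq NH4Cl
Reagents that add atoms: N-phenylbis(trifluoromethanesulfonimide) O=S(=O)(N(c1ccccc1)S(=O)(=O)C(F)(F)F)C(F)(F)F
Why: Enol triflate formation: only the C3–H can be removed, and O-sulfonylation of the potassium enolate gives the tetrasubstituted vinyl triflate without touching C1.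

Step 6
Reactants: 6 ethyl (1S)-1,3-dimethyl-2-[(trifluoromethanesulfonyl)oxy]cyclohex-2-ene-1-carboxylate
Product: 7 [(1R)-1,3-dimethyl-2-[(trifluoromethanesulfonyl)oxy]cyclohex-2-en-1-yl]methanol
Conditions: i-Bu2AlH (2.5 equiv), CH2Cl2, −78 to 0 °C; Rochelle salt
Reagents that add atoms: none
Why: Hydride reduction of the ester to the primary alcohol (later C18–OH), which the vinyl triflate tolerates at low temperature; the descriptor changes only through priorities.

Step 7
Reactants: 7 [(1R)-1,3-dimethyl-2-[(trifluoromethanesulfonyl)oxy]cyclohex-2-en-1-yl]methanol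
Product: 9 1-[(6S)-6-(hydroxymethyl)-2,6-dimethylcyclohex-1-en-1-yl]ethan-1-one, via enol ether 8 (not isolated)
Conditions: Pd(PPh3)4 (5 mol%), LiCl, tributyl(1-ethoxyvinyl)stannane, 1,4-dioxane, 100 °C; then 1 M HCl, THF, rt
Reagents that add atoms: tributyl(1-ethoxyvinyl)stannane C=C(OCC)[Sn](CCCC)(CCCC)CCCC; water O
Why: Stille coupling of the hindered vinyl triflate with an acyl-anion equivalent, then acid hydrolysis of enol ether 8 to the methyl ketone (C6, C7).

Step 8
Reactants: 9 1-[(6S)-6-(hydroxymethyl)-2,6-dimethylcyclohex-1-en-1-yl]ethan-1-one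
Product: 10 [(1S)-2-acetyl-1,3-dimethylcyclohex-2-en-1-yl]methyl 3-oxobutanoate
Conditions: 2,2,6-trimethyl-4H-1,3-dioxin-4-one, toluene, 110 °C
Reagents that add atoms: 2,2,6-trimethyl-4H-1,3-dioxin-4-one CC1=CC(=O)OC(C)(C)O1
Why: Acetoacetylation: thermal retro-[4+2] fragmentation of the dioxinone releases acetylketene, which the neopentyl alcohol traps to give the β-keto ester that carries C11, C9, C8 and C17.

Step 9
Reactants: 10 [(1S)-2-acetyl-1,3-dimethylcyclohex-2-en-1-yl]methyl 3-oxobutanoate
Product: 13 6-oxo-12,13,14,15,16-pentanorlabd-7-en-11,18-olide (cis-fused, 5β-H, 9β-H), via keto lactone 11 (not isolated), via aldol adduct 12 (not isolated)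
Conditions: KOt-Bu (1.2 equiv), t-BuOH/THF, 25 to 70 °C; aq NH4Cl
Reagents that add atoms: none
Why: tert-Butoxide ionizes the acetoacetate (C9–H) and the tethered enolate adds to C10 of the C5=C10–C6=O enone (11); after proton exchange the C7 enolate of the C6 methyl ketone attacks the C8 ketone (12) and E1cB loss of water gives the C7=C8–C6=O enone. The closest known reaction is the acetoacetate–enone Michael/aldol condensation (Robinson annulation, as in the Hagemann-ester and isophorone-carboxylate syntheses), here run intramolecularly. The lactone ring closes by a 7-endo-trig conjugate addition and ring B by a 6-(enolendo)-exo-trig aldol addition, C7–C8 being the ring-closing bond of the carbocycle. C10 is controlled by the tether, since the C18–O–C11 link can deliver C9 only to the α-face of C10, cis to C18; the bridged intermediate forces C9 (C11 α) and C5 (5β-H, cis fusion) into configurations that are corrected in step 10. The step needs attack at C10 in place of addition to the C6 carbonyl, and an aldol from C7 onto C8 in place of one from C17 onto C6; the soft stabilized enolate and the ring size should secure the first, the hindered, doubly flanked C6 ketone and the irreversible dehydration the second.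

Step 10
Reactants: 13 6-oxo-12,13,14,15,16-pentanorlabd-7-en-11,18-olide (5β-H, 9β-H)
Product: 15 methyl 18-hydroxy-6-oxo-12,13,14,15,16-pentanorlabd-7-en-11-oate (trans-fused, 5α-H, 9α-H), via cis-fused hydroxy ester 14 (not isolated)
Conditions: NaOMe (2 equiv), MeOH, 65 °C; AcOH
Reagents that add atoms: methanol CO
Why: Methoxide opens the strained lactone by transesterification; once untethered, C5 (α to the C6 ketone) should equilibrate to the trans-fused decalin and C9 (vinylogous β-keto ester position) epimerizes freely, 15 being drawn as the 9α-H epimer that is consumed in step 12.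

Step 11
Reactants: 15 methyl 18-hydroxy-6-oxo-12,13,14,15,16-pentanorlabd-7-en-11-oate
Product: 16 methyl 18-[(tert-butyldimethylsilyl)oxy]-6-oxo-12,13,14,15,16-pentanorlabd-7-en-11-oate
Conditions: t-BuMe2SiCl, imidazole, DMF, rt
Reagents that add atoms: tert-butyldimethylsilyl chloride CC(C)(C)[Si](C)(C)Cl
Why: Silylation of the primary neopentyl alcohol protects O18 through the reductions and the acetylation that follow.

Step 12
Reactants: 16 methyl 18-[(tert-butyldimethylsilyl)oxy]-6-oxo-12,13,14,15,16-pentanorlabd-7-en-11-oate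
Product: 17 methyl 18-[(tert-butyldimethylsilyl)oxy]-7α,8α-epoxy-6-oxo-12,13,14,15,16-pentanorlabdan-11-oate
Conditions: 30% H2O2, NaOH (0.2 equiv), MeOH, 0 °C
Reagents that add atoms: hydrogen peroxide OO
Why: Weitz–Scheffer nucleophilic epoxidation: hydroperoxide should add to C8 from the α-face, away from the axial C20 methyl and the β-ester at C9, and because the C9 epimers interconvert under the basic conditions the 9α-H epimer is drained (Curtin–Hammett).

Step 13
Reactants: 17 methyl 18-[(tert-butyldimethylsilyl)oxy]-7α,8α-epoxy-6-oxo-12,13,14,15,16-pentanorlabdan-11-oate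
Product: 19 18-[(tert-butyldimethylsilyl)oxy]-12,13,14,15,16-pentanorlabdane-6α,8α,11-triol, via hydroxy ketone 18 (not isolated)
Conditions: Li (excess), NH3(l)/THF, −78 °C; EtOH, −78 to −33 °C; NH4Cl
Reagents that add atoms: none
Why: Dissolving-metal reduction: two-electron cleavage of the C7–O bond of the α,β-epoxy ketone keeps the C8–O bond (8α-OH, 18), the C6 ketone is then reduced under thermodynamic control to the equatorial 6α-alcohol, and the methyl ester is reduced (Bouveault–Blanc) to the C11 alcohol.

Step 14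
Reactants: 19 18-[(tert-butyldimethylsilyl)oxy]-12,13,14,15,16-pentanorlabdane-6α,8α,11-triol
Product: 20 11-iodo-18-[(tert-butyldimethylsilyl)oxy]-12,13,14,15,16-pentanorlabdane-6α,8α-diol
Conditions: I2, PPh3, imidazole, CH2Cl2, 0 °C to rt
Reagents that add atoms: iodine II
Why: Appel-type iodination (SN2 displacement of the oxyphosphonium by iodide) should be selective for the primary C11 alcohol over the hindered secondary 6-OH and the tertiary 8-OH.

Step 15
Reactants: 21 isoprene
Product: 23 tributyl(2-methylidenebut-3-en-1-yl)stannane, via allylpotassium 22 (not isolated)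
Conditions: lithium 2,2,6,6-tetramethylpiperidide, KOt-Bu, THF, −78 °C; Bu3SnCl, −78 °C to rt
Reagents that add atoms: tributyltin chloride CCCC[Sn](Cl)(CCCC)CCCC
Why: Allylic metalation of the isoprene methyl group by the mixed lithium amide/potassium alkoxide base gives the 2-vinylallyl potassium species 22, which is stannylated at carbon.

Step 16
Reactants: 20 11-iodo-18-[(tert-butyldimethylsilyl)oxy]-12,13,14,15,16-pentanorlabdane-6α,8α-diol; 23 tributyl(2-methylidenebut-3-en-1-yl)stannane
Product: 24 18-[(tert-butyldimethylsilyl)oxy]labda-13(16),14-diene-6α,8α-diol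
Conditions: AIBN (cat.), benzene, 80 °C
Reagents that add atoms: none
Why: Keck radical allylation: the C11 radical adds to the methylidene terminus of the stannane and β-scission of tin leaves the 2-substituted buta-1,3-diene; the neutral chain tolerates the free hydroxyls and avoids Grob fragmentation of an 8-oxido 11-iodide.

Step 17
Reactants: 24 18-[(tert-butyldimethylsilyl)oxy]labda-13(16),14-diene-6α,8α-diol
Product: 25 6α-acetoxy-18-[(tert-butyldimethylsilyl)oxy]labda-13(16),14-dien-8α-ol
Conditions: Ac2O, DMAP (cat.), pyridine, rt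
Reagents that add atoms: acetic anhydride CC(=O)OC(C)=O
Why: DMAP-catalysed acylation esterifies the secondary 6α-OH while the tertiary 8α-OH stays free.

Step 18
Reactants: 25 6α-acetoxy-18-[(tert-butyldimethylsilyl)oxy]labda-13(16),14-dien-8α-ol
Product: 26 (4S,5S,6R,8S,9S,10R)-6-acetoxylabda-13(16),14-diene-8,18-diol (target)
Conditions: Bu4NF, AcOH, THF, 0 °C to rt
Reagents that add atoms: none
Why: Fluoride-induced desilylation buffered with acetic acid frees O18 and should not cleave or move the acetate.

**Compound list**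

1 | ethyl 2-oxocyclohexane-1-carboxylate | CCOC(=O)C1CCCCC1=O | starting material
2 | ethyl (1R,2R)-2-hydroxycyclohexane-1-carboxylate | CCOC(=O)[C@@H]1CCCC[C@H]1O | intermediate
3 | ethyl (1S,2R)-2-hydroxy-1-methylcyclohexane-1-carboxylate | CCOC(=O)[C@@]1(C)CCCC[C@H]1O | intermediate
4 | ethyl (1S)-1-methyl-2-oxocyclohexane-1-carboxylate | CCOC(=O)[C@@]1(C)CCCCC1=O | intermediate
5 | ethyl (1S)-1,3-dimethyl-2-oxocyclohexane-1-carboxylate (C3 epimers) | CCOC(=O)[C@@]1(C)CCCC(C)C1=O | intermediate
6 | ethyl (1S)-1,3-dimethyl-2-[(trifluoromethanesulfonyl)oxy]cyclohex-2-ene-1-carboxylate | CCOC(=O)[C@@]1(C)CCCC(C)=C1OS(=O)(=O)C(F)(F)F | intermediate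
7 | [(1R)-1,3-dimethyl-2-[(trifluoromethanesulfonyl)oxy]cyclohex-2-en-1-yl]methanol | OC[C@@]1(C)CCCC(C)=C1OS(=O)(=O)C(F)(F)F | intermediate
8 | [(1S)-2-(1-ethoxyethenyl)-1,3-dimethylcyclohex-2-en-1-yl]methanol | OC[C@@]1(C)CCCC(C)=C1C(=C)OCC | intermediate
9 | 1-[(6S)-6-(hydroxymethyl)-2,6-dimethylcyclohex-1-en-1-yl]ethan-1-one | OC[C@@]1(C)CCCC(C)=C1C(C)=O | intermediate
10 | [(1S)-2-acetyl-1,3-dimethylcyclohex-2-en-1-yl]methyl 3-oxobutanoate | CC(=O)CC(=O)OC[C@@]1(C)CCCC(C)=C1C(C)=O | intermediate
11 | 6,8-dioxo-7,8-seco-12,13,14,15,16-pentanorlabdan-11,18-olide (5β-H; C9 on the α-face of C10) | O=C1OC[C@@]2(C)CCC[C@](C)([C@H]2C(C)=O)[C@@H]1C(C)=O | intermediate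
12 | 8-hydroxy-6-oxo-12,13,14,15,16-pentanorlabdan-11,18-olide (5β-H, 9β-H; C8 unassigned) | O=C1OC[C@@]2(C)CCC[C@@]3(C)[C@@H]1C(C)(O)CC(=O)[C@@H]23 | intermediate
13 | 6-oxo-12,13,14,15,16-pentanorlabd-7-en-11,18-olide (cis-fused, 5β-H, 9β-H) | O=C1OC[C@@]2(C)CCC[C@@]3(C)[C@@H]1C(C)=CC(=O)[C@@H]23 | intermediate
14 | methyl 18-hydroxy-6-oxo-12,13,14,15,16-pentanorlabd-7-en-11-oate, 5β-H,9β-H isomer | COC(=O)[C@@H]1[C@]2(C)CCC[C@](C)(CO)[C@@H]2C(=O)C=C1C | intermediate
15 | methyl 18-hydroxy-6-oxo-12,13,14,15,16-pentanorlabd-7-en-11-oate (5α-H, 9α-H) | COC(=O)[C@H]1[C@]2(C)CCC[C@](C)(CO)[C@H]2C(=O)C=C1C | intermediate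
16 | methyl 18-[(tert-butyldimethylsilyl)oxy]-6-oxo-12,13,14,15,16-pentanorlabd-7-en-11-oate | COC(=O)[C@H]1[C@]2(C)CCC[C@](C)(CO[Si](C)(C)C(C)(C)C)[C@H]2C(=O)C=C1C | intermediate
17 | methyl 18-[(tert-butyldimethylsilyl)oxy]-7α,8α-epoxy-6-oxo-12,13,14,15,16-pentanorlabdan-11-oate | COC(=O)[C@H]1[C@]2(C)CCC[C@](C)(CO[Si](C)(C)C(C)(C)C)[C@H]2C(=O)[C@@H]3O[C@]13C | intermediate
18 | methyl 18-[(tert-butyldimethylsilyl)oxy]-8α-hydroxy-6-oxo-12,13,14,15,16-pentanorlabdan-11-oate | COC(=O)[C@H]1[C@]2(C)CCC[C@](C)(CO[Si](C)(C)C(C)(C)C)[C@H]2C(=O)C[C@]1(C)O | intermediate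
19 | 18-[(tert-butyldimethylsilyl)oxy]-12,13,14,15,16-pentanorlabdane-6α,8α,11-triol | OC[C@H]1[C@]2(C)CCC[C@](C)(CO[Si](C)(C)C(C)(C)C)[C@H]2[C@H](O)C[C@]1(C)O | intermediate
20 | 11-iodo-18-[(tert-butyldimethylsilyl)oxy]-12,13,14,15,16-pentanorlabdane-6α,8α-diol | IC[C@H]1[C@]2(C)CCC[C@](C)(CO[Si](C)(C)C(C)(C)C)[C@H]2[C@H](O)C[C@]1(C)O | intermediate
21 | isoprene (2-methylbuta-1,3-diene) | C=CC(C)=C | starting material
22 | (2-methylidenebut-3-en-1-yl)potassium | [K]CC(=C)C=C | intermediate
23 | tributyl(2-methylidenebut-3-en-1-yl)stannane | C=CC(=C)C[Sn](CCCC)(CCCC)CCCC | intermediate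
24 | 18-[(tert-butyldimethylsilyl)oxy]labda-13(16),14-diene-6α,8α-diol | C=CC(=C)CC[C@H]1[C@]2(C)CCC[C@](C)(CO[Si](C)(C)C(C)(C)C)[C@H]2[C@H](O)C[C@]1(C)O | intermediate
25 | 6α-acetoxy-18-[(tert-butyldimethylsilyl)oxy]labda-13(16),14-dien-8α-ol | C=CC(=C)CC[C@H]1[C@]2(C)CCC[C@](C)(CO[Si](C)(C)C(C)(C)C)[C@H]2[C@H](OC(C)=O)C[C@]1(C)O | intermediate
26 | (4S,5S,6R,8S,9S,10R)-6-acetoxylabda-13(16),14-diene-8,18-diol | C=CC(=C)CC[C@H]1[C@]2(C)CCC[C@](C)(CO)[C@H]2[C@H](OC(C)=O)C[C@]1(C)O | target

**Step count.** Total: 18 steps. Longest linear sequence: 17 steps (steps 1–14 and 16–18; step 15 is a side branch).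

**Steps most likely to fail**

Step 9. The conjugate addition may be too slow or uphill: the enone is tetrasubstituted and twisted, the ring being closed is seven-membered, and a quaternary centre is formed, so retro-Claisen cleavage or intermolecular reactions could take over. The fallback replaces the Michael addition by a π-allylpalladium alkylation and sets out from 9. Luche reduction (NaBH4, CeCl3) should give the diol, 1-[(6S)-6-(hydroxymethyl)-2,6-dimethylcyclohex-1-en-1-yl]ethan-1-ol F1. Both hydroxyls are acetoacetylated with the dioxinone of step 8 to the bis(3-oxobutanoate) F2. Pd(PPh3)4 ionizes the allylic ester with loss of CO2 and acetone (Tsuji–Trost alkylation), and the tethered β-keto ester should attack the C10 terminus of the allyl complex on the face of C18, the ring size excluding the C6 terminus, to give the ethylidene keto lactone F3. Hydroboration–oxidation (BH3·THF; H2O2, NaOH) from the β-face, the α-face being covered by the lactone, also reduces the C8 ketone and gives the diol lactone F4. Dess–Martin oxidation returns the route at 11, which the base of step 9 condenses to 13.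

Step 13. Retro-aldol opening of the 8-oxido ketone or 8-oxido ester may compete before the carbonyl groups are reduced, and the ester reduction may be incomplete. The fallback avoids the dissolving metal and sets out from 17. Wharton transposition (N2H4·H2O, AcOH, MeOH) should give the allylic alcohol, methyl 18-[(tert-butyldimethylsilyl)oxy]-8α-hydroxy-12,13,14,15,16-pentanorlabd-6-en-11-oate F5. Hydroboration–oxidation places oxygen at C6 (distal to the C8 oxygen) from the α-face, giving methyl 18-[(tert-butyldimethylsilyl)oxy]-6α,8α-dihydroxy-12,13,14,15,16-pentanorlabdan-11-oate F6. LiAlH4 reduces the ester and returns the route at 19.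

Step 16. The alkyl radical may add to the diene of reagent or product, and chain propagation may be poor. The fallback builds the diene after the radical step and sets out from 20. Radical allylation with 2,3-dibromopropene ((Bu3Sn)2, hν, benzene) should give the vinyl bromide, 13-bromo-18-[(tert-butyldimethylsilyl)oxy]-14,15-dinorlabd-13(16)-ene-6α,8α-diol F7. Stille coupling with tributyl(vinyl)stannane (Pd(PPh3)4, DMF, 80 °C) returns the route at 24.

Further compounds

F1 | step 9 | 1-[(6S)-6-(hydroxymethyl)-2,6-dimethylcyclohex-1-en-1-yl]ethan-1-ol (carbinol epimers) | OC[C@@]1(C)CCCC(C)=C1C(C)O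
F2 | step 9 | 1-[(6S)-2,6-dimethyl-6-{[(3-oxobutanoyl)oxy]methyl}cyclohex-1-en-1-yl]ethyl 3-oxobutanoate | CC(=O)CC(=O)OC[C@@]1(C)CCCC(C)=C1C(C)OC(=O)CC(C)=O
F3 | step 9 | 8-oxo-7,8-seco-12,13,14,15,16-pentanorlabd-5-en-11,18-olide (C9 and alkene geometry unassigned) | CC=C1[C@@]2(C)CCC[C@]1(C)COC(=O)C2C(C)=O
F4 | step 9 | 6,8-dihydroxy-7,8-seco-12,13,14,15,16-pentanorlabdan-11,18-olide (5β-H; carbinols and C9 unassigned) | O=C1OC[C@@]2(C)CCC[C@](C)([C@H]2C(C)O)C1C(C)O
F5 | step 13 | methyl 18-[(tert-butyldimethylsilyl)oxy]-8α-hydroxy-12,13,14,15,16-pentanorlabd-6-en-11-oate | COC(=O)[C@H]1[C@]2(C)CCC[C@](C)(CO[Si](C)(C)C(C)(C)C)[C@H]2C=C[C@]1(C)O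
F6 | step 13 | methyl 18-[(tert-butyldimethylsilyl)oxy]-6α,8α-dihydroxy-12,13,14,15,16-pentanorlabdan-11-oate | COC(=O)[C@H]1[C@]2(C)CCC[C@](C)(CO[Si](C)(C)C(C)(C)C)[C@H]2[C@H](O)C[C@]1(C)O
F7 | step 16 | 13-bromo-18-[(tert-butyldimethylsilyl)oxy]-14,15-dinorlabd-13(16)-ene-6α,8α-diol | C=C(Br)CC[C@H]1[C@]2(C)CCC[C@](C)(CO[Si](C)(C)C(C)(C)C)[C@H]2[C@H](O)C[C@]1(C)O
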